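At the reading, 1.5 h after the start, I have to give the share of target in target plus side product for each flask below.

| flask | substrate | reagent | free catalyst | remark | time |
|---|---|---|---|---|---|
| theta | 20 mM | 12 mM | 0.20 mM | run made earlier |  |
| delta | 20 mM | 6 mM | 0.20 mM | run made earlier |  |
| beta | 20 mM | 9 mM | 0.20 mM | run made earlier |  |
| alpha | 20 mM | 12 mM | 0.10 mM | run made earlier |  |
| south-east | 20 mM (fed, over 80 min) | 12.0 mM | 0.20 mM | all else is in the flask from the start; the feed brings no volume worth counting | 1.5 h |
| west | 20 mM | 12.0 mM | 0.20 mM | everything together at the start | 1.5 h |
| south | 20 mM | 12.0 mM (fed, over 80 min) | 0.20 mM | all else is in the flask from the start; the feed brings no volume worth counting | 1.5 h |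
| south-west | 20 mM | 12.0 mM (in portions, 3, over 80 min) | 0.20 mM | first portion at the start, last at 80 min | 1.5 h |

| run | time / min | target / % | side product / % |
|---|---|---|---|
| theta | 8.00 | 15 | 3 |
| theta | 15.0 | 32 | 14 |
| theta | 25.0 | 41 | 22 |
| theta | 50.0 | 58 | 35 |
| theta | 90.0 | 61 | 37 |
| delta | 20.0 | 22 | 13 |
| delta | 40.0 | 29 | 23 |
| delta | 60.0 | 29 | 27 |
| delta | 80.0 | 27 | 27 |
| delta | 120 | 30 | 31 |
| beta | 20.0 | 30 | 15 |
| beta | 40.0 | 37 | 28 |
| beta | 60.0 | 43 | 37 |
| beta | 80.0 | 43 | 38 |
| beta | 120 | 42 | 41 |
| alpha | 8.00 | 10 | 5 |
| alpha | 15.0 | 16 | 6 |
| alpha | 30.0 | 30 | 18 |
| alpha | 60.0 | 46 | 31 |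
| alpha | 120 | 57 | 41 |

(readings scatter by 2 percentage points)

* the flask with the highest share of target in target plus side product ("all alike" if they lie within 1.5 percentage points) (south-east / west / south / south-west / all alike)
* share of target in target plus side product at the end, south-east
* share of target in target plus side product at the end, west
* share of target in target plus side product at the end, south
* share of target in target plus side product at the end, south-west

- what was read earlier has a scatter of 2 percentage points, one standard deviation

The latest readings come first. Target stands at 12.2 mM on 12 mM of reagent in the theta run, at 8.40 mM on 9 mM in the beta run and at 6.00 mM on 6 mM in the delta run. So within the scatter each reagent gives about one target, and reagent is the limiting reagent for target.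

I therefore carry the target ceiling c, the reagent charge over the substrate charge, 60.0 % here. In a flask with these charges, once the substrate is consumed, the substrate that did not become target stands as side product, so the share equals c. South-east, west, south and south-west each carry 20 mM of substrate and 12.0 mM of reagent, so how a charge goes in leaves c unchanged. I expect each flask near c, apart by what is unfinished at the reading.

The forecast names south-east and gives 64 %, 62 %, 46 % and 47 % in the order asked. It differs from my reckoning on the reagent-fed flasks: “Portions give about 47%, and conversion may be incomplete”.

The simulation names south-east and gives 65.6 %, 60.9 %, 60.3 % and 58.0 %.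

    reagent + free catalyst → catalyst intermediate A (k = 8.06 /M/s)
    catalyst intermediate C → free catalyst + target (k = 0.493 /s)
    substrate + catalyst intermediate A → catalyst intermediate B (k = 8.50 /M/s)
    substrate + by-product → side product (k = 0.0906 /M/s)
    catalyst intermediate B → by-product + catalyst intermediate C (k = 0.213 /s)
    2 catalyst intermediate B → spent catalyst (k = 1.68 /M/s)

South gives 60.3 %, above the forecast's 46 % and close to c, with 11 % of its substrate and 10 % of its reagent still there at the reading. The neighbour of south-west charged with 3.0 mM of reagent has its own ceiling, 15.0 %. That flask has 13.9 % of its reagent left at the reading, so the reagent used comes to 12.9 % of the substrate charged, and after 1.50 h it holds 12.9 % of target.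

The earlier runs and the new flask were computed with constants of no real substance, and the scatter is random.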